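**Retrosynthetic overview**

1. Target 29 ⇐ allylic alcohol 23 (angelate on C5–OH, silyl→acetate at C2, PMB off C6); 23 ⇐ ring allylsilane 21 by epoxidation and desilylative opening, which gives C5–O and C4=CH2 together; isopropyl ⇐ acetyl (19).
2. Hexahydroindene 19 ⇐ acyclic tetraenone 18 by intramolecular Diels–Alder reaction: the bonds C6–C7 (carbinol carbon to the isopropyl-bearing carbon) and C3a–C7a form in one step, so the cyclopentane and the cyclohexene arise together (the five-membered ring slightly ahead in the asynchronous transition state).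
3. 18 ⇐ alkenylstannane 14 + (E)-4-iodobut-3-en-2-one 17 by Stille coupling in the same flask.
4. Enabling feature: the six-membered ring C3a–C4–C5–C6–C7–C7a carries oxygen on C6 and a C4(=CH2)–C5(O) unit, which is the retron of a 1-alkoxy-3-(silylmethyl)diene plus an enone; C3–C2–C1 of the five-membered ring is the three-atom tether, and the C2 stereocenter next to the Z-ethylidene relays chirality by allylic 1,3-strain.
5. 14 ⇐ methyl 4-chloro-4-oxobutanoate via ynone, asymmetric transfer hydrogenation, hydrostannation, vinylogous ester, dienyl triflate and allylsilane.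

Key step: step 10

Remark on the chemistry: the bicyclic core is numbered as in 1H-indene (C1 ethylidene carbon, C2 acetoxy carbon, C3a/C7a ring fusion, C4 methylidene carbon, C5 angelate carbon, C6 carbinol carbon, C7 isopropyl carbon), β is the face of H-3a, and reagents 2, 7 and 13 are taken as purchased.

**Route**

Step 1
Reactants: 1 methyl 4-chloro-4-oxobutanoate; 2 tributyl(prop-1-yn-1-yl)stannane
Product: 3 methyl 4-oxohept-5-ynoate
Conditions: PdCl2(PPh3)2 (2 mol %), 1,2-dichloroethane, 70 °C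
Reagents that add atoms: none
Why: Acyl Stille coupling of an acid chloride with an alkynylstannane should give the ynone while the methyl ester stays untouched.

Step 2
Reactants: 3 methyl 4-oxohept-5-ynoate
Product: 4 methyl (4S)-4-hydroxyhept-5-ynoate
Conditions: Ru[(S,S)-TsDPEN](p-cymene) (1 mol %), i-PrOH, 25 °C; used without storage
Reagents that add atoms: none
Why: Noyori asymmetric transfer hydrogenation of an alkynyl ketone, in which the alkynyl group plays the role of the aryl group, should set C4 as S with the (S,S)-catalyst; this is the only stereocenter carried into the key step.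

Step 3
Reactants: 4 methyl (4S)-4-hydroxyhept-5-ynoate
Product: 5 methyl (4S,5E)-4-hydroxy-5-(tributylstannyl)hept-5-enoate
Conditions: Bu3SnH (slow addition), PdCl2(PPh3)2 (2 mol %), THF, 0 °C
Reagents that add atoms: tributyltin hydride, CCCC[SnH](CCCC)CCCC
Why: Palladium-catalysed syn-hydrostannation of a propargylic alcohol should place tin on the alkyne carbon next to the free hydroxyl and hydrogen on the methyl-bearing carbon, so that the methyl group ends cis to the carbinol carbon (the future Z-ethylidene).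

Step 4
Reactants: 5 methyl (4S,5E)-4-hydroxy-5-(tributylstannyl)hept-5-enoate
Product: 6 methyl (4S,5E)-4-{[tert-butyl(dimethyl)silyl]oxy}-5-(tributylstannyl)hept-5-enoate
Conditions: TBSCl, imidazole, DMF, 25 °C
Reagents that add atoms: tert-butyldimethylsilyl chloride, CC(C)(C)[Si](C)(C)Cl
Why: Standard silylation of a secondary alcohol protects the carbinol, prevents lactonisation and provides the bulky group used later for facial control.

Step 5
Reactants: 6 methyl (4S,5E)-4-{[tert-butyl(dimethyl)silyl]oxy}-5-(tributylstannyl)hept-5-enoate; 7 ethynylmagnesium bromide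
Product: 9 (6S,7E)-6-{[tert-butyl(dimethyl)silyl]oxy}-7-(tributylstannyl)non-7-en-1-yn-3-one, via Weinreb amide 8 (not isolated)
Conditions: MeNH(OMe)·HCl, i-PrMgCl, THF, −20 °C; then 7, −20 → 0 °C; aq NH4Cl
Reagents that add atoms: none
Why: Ester aminolysis with the magnesium amide gives the Weinreb amide in the flask, and Grignard addition stops at the ketone through the chelated tetrahedral intermediate (Weinreb ketone synthesis); the alkenylstannane and silyl ether are inert.

Step 6
Reactants: 9 (6S,7E)-6-{[tert-butyl(dimethyl)silyl]oxy}-7-(tributylstannyl)non-7-en-1-yn-3-one; 10 (4-methoxyphenyl)methanol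
Product: 11 (1E,6S,7E)-6-{[tert-butyl(dimethyl)silyl]oxy}-1-[(4-methoxyphenyl)methoxy]-7-(tributylstannyl)nona-1,7-dien-3-one
Conditions: DABCO (10 mol %), CH2Cl2, 0 → 25 °C
Reagents that add atoms: none
Why: Amine-catalysed oxa-Michael addition of an alcohol to a terminal ynone should give the E-configured β-alkoxy enone (vinylogous ester).

Step 7
Reactants: 11 (1E,6S,7E)-6-{[tert-butyl(dimethyl)silyl]oxy}-1-[(4-methoxyphenyl)methoxy]-7-(tributylstannyl)nona-1,7-dien-3-one
Product: 12 (1E,3Z,6S,7E)-6-{[tert-butyl(dimethyl)silyl]oxy}-1-[(4-methoxyphenyl)methoxy]-7-(tributylstannyl)nona-1,3,7-trien-3-yl trifluoromethanesulfonate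
Conditions: KN(SiMe3)2, THF, −78 °C; then PhNTf2, −78 → −20 °C
Reagents that add atoms: N-phenylbis(trifluoromethanesulfonimide), O=S(=O)(N(c1ccccc1)S(=O)(=O)C(F)(F)F)C(F)(F)F
Why: Kinetic α′-deprotonation of the vinylogous ester should give the Z-enolate (as in the silylation of such ketones to 1-alkoxy-3-siloxydienes), and O-triflation fixes the 3Z geometry that places the tether on the outside of the s-cis diene.

Step 8
Reactants: 12 (1E,3Z,6S,7E)-6-{[tert-butyl(dimethyl)silyl]oxy}-1-[(4-methoxyphenyl)methoxy]-7-(tributylstannyl)nona-1,3,7-trien-3-yl trifluoromethanesulfonate; 13 [(trimethylsilyl)methyl]magnesium chloride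
Product: 14 (1E,3Z,6S,7E)-6-{[tert-butyl(dimethyl)silyl]oxy}-1-[(4-methoxyphenyl)methoxy]-7-(tributylstannyl)-3-[(trimethylsilyl)methyl]nona-1,3,7-triene
Conditions: Fe(acac)3 (5 mol %), THF/NMP, −30 °C
Reagents that add atoms: none
Why: Iron-catalysed Kumada-type coupling of an alkenyl triflate with a Grignard reagent lacking β-hydrogens should proceed with retention of geometry; iron is chosen because it does not engage the alkenylstannane.

Step 9
Reactants: 15 but-3-yn-2-one
Product: 17 (E)-4-iodobut-3-en-2-one, via (Z)-4-iodobut-3-en-2-one 16 (not isolated)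
Conditions: NaI, AcOH, 25 °C; then HI (cat.), toluene, 80 °C
Reagents that add atoms: sodium iodide, [Na+].[I-]
Why: Conjugate anti-hydroiodination of the ynone gives the Z-iodoenone, which acid-catalysed addition–elimination should equilibrate to the more stable E isomer.

Step 10
Reactants: 14 (1E,3Z,6S,7E)-6-{[tert-butyl(dimethyl)silyl]oxy}-1-[(4-methoxyphenyl)methoxy]-7-(tributylstannyl)-3-[(trimethylsilyl)methyl]nona-1,3,7-triene; 17 (E)-4-iodobut-3-en-2-one
Product: 19 1-[(1Z,2S,3aR,6R,7S,7aR)-2-{[tert-butyl(dimethyl)silyl]oxy}-1-ethylidene-6-[(4-methoxyphenyl)methoxy]-4-[(trimethylsilyl)methyl]-2,3,3a,6,7,7a-hexahydro-1H-inden-7-yl]ethan-1-one, via tetraenone 18 (not isolated)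
Conditions: Pd2(dba)3 (2.5 mol %), AsPh3 (20 mol %), CuI (10 mol %), NMP, 25 °C; then 60 °C (BHT)
Reagents that add atoms: none
Why: Stille coupling with retention at both partners gives tetraenone 18, whose 1-alkoxy-3-(silylmethyl)diene and E-enone are joined by the three-atom C3–C2–C1 bridge and should undergo an intramolecular normal-demand [4+2] cycloaddition. The closest known reaction type is the tandem Stille coupling/intramolecular Diels–Alder reaction of terminally activated 1,3,8-nonatrienes, together with the cycloadditions of 2-(trimethylsilylmethyl)butadienes and 1-alkoxydienes with enones. The cyclopentane is closed by the internal C3a–C7a bond (diene terminus onto the enone β-carbon) and the cyclohexene by the peripheral C6–C7 bond, both suprafacially in one concerted, asynchronous step. C7a/C7 trans follows from the E-enone, C3a/C6 cis from the two outside substituents of the 1E,3Z-diene, and the cis C7-acetyl/C6-ether relation together with the trans ring fusion from the endo transition state (acetyl under the diene). The absolute sense comes from C2: in the trans-fused transition state the silyloxy group should take the position turned away from the Z-methyl of the ethylidene (allylic 1,3-strain). The step needs endo over exo and one diene face; the matched polarisation (donor-activated diene terminus C3a onto enone β-carbon C7a) advances the internal bond and should favour the trans-fused endo mode, and the bulky silyl ether at C2 secures the face.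

Step 11
Reactants: 19 the methyl ketone from step 10
Product: 20 tert-butyl({(1Z,2S,3aR,6R,7R,7aR)-1-ethylidene-6-[(4-methoxyphenyl)methoxy]-7-(prop-1-en-2-yl)-4-[(trimethylsilyl)methyl]-2,3,3a,6,7,7a-hexahydro-1H-inden-2-yl}oxy)dimethylsilane
Conditions: Ph3PCH3Br, KN(SiMe3)2, THF, 0 → 25 °C
Reagents that add atoms: methyltriphenylphosphonium bromide, C[P+](c1ccccc1)(c1ccccc1)c1ccccc1.[Br-]
Why: Wittig methylenation of the methyl ketone should be faster than enolisation toward C7, whose equatorial acetyl group is in any case the thermodynamically preferred epimer.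

Step 12
Reactants: 20 the isopropenyl compound from step 11
Product: 21 tert-butyl({(1Z,2S,3aR,6S,7S,7aR)-1-ethylidene-6-[(4-methoxyphenyl)methoxy]-7-(propan-2-yl)-4-[(trimethylsilyl)methyl]-2,3,3a,6,7,7a-hexahydro-1H-inden-2-yl}oxy)dimethylsilane
Conditions: H2 (1 atm), RhCl(PPh3)3 (5 mol %), toluene/EtOH, 25 °C
Reagents that add atoms: none
Why: Homogeneous hydrogenation with RhCl(PPh3)3 should reduce the 1,1-disubstituted isopropenyl group and leave the two trisubstituted alkenes (ring allylsilane, ethylidene) alone, as in the selective reduction of isopropenyl groups in terpenes.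

Step 13
Reactants: 21 the isopropyl allylsilane from step 12
Product: 23 (1Z,2S,3aR,5S,6S,7S,7aR)-2-{[tert-butyl(dimethyl)silyl]oxy}-1-ethylidene-6-[(4-methoxyphenyl)methoxy]-4-methylidene-7-(propan-2-yl)octahydro-1H-inden-5-ol, via epoxysilane 22 (not isolated)
Conditions: mCPBA (1.05 equiv), NaHCO3, CH2Cl2, −20 °C; then PPTS (cat.), MeOH, 0 °C
Reagents that add atoms: 3-chloroperoxybenzoic acid, OOC(=O)c1cccc(Cl)c1
Why: Prilezhaev epoxidation should pick the more nucleophilic allylsilane double bond and occur on the β face, anti to the pseudoaxial C6 ether, which sets C5; acid then opens the β-silyl epoxide with loss of silicon (Peterson-type elimination) to the transposed allylic alcohol with the exocyclic methylidene.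

Step 14
Reactants: 23 the allylic alcohol from step 13; 24 angelic acid [(2Z)-2-methylbut-2-enoic acid]
Product: 26 (1Z,2S,3aR,5S,6S,7S,7aR)-2-{[tert-butyl(dimethyl)silyl]oxy}-1-ethylidene-6-[(4-methoxyphenyl)methoxy]-4-methylidene-7-(propan-2-yl)octahydro-1H-inden-5-yl (2Z)-2-methylbut-2-enoate, via mixed anhydride 25 (not isolated)
Conditions: 2,4,6-trichlorobenzoyl chloride, Et3N, toluene, 25 °C; then 23, DMAP, toluene, 25 °C
Reagents that add atoms: none
Why: Yamaguchi esterification acylates the only free hydroxyl under mild conditions that should keep the Z geometry of the angelate.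

Step 15
Reactants: 26 the angelate silyl ether from step 14
Product: 27 (1Z,2S,3aR,5S,6S,7S,7aR)-1-ethylidene-2-hydroxy-6-[(4-methoxyphenyl)methoxy]-4-methylidene-7-(propan-2-yl)octahydro-1H-inden-5-yl (2Z)-2-methylbut-2-enoate
Conditions: HF·pyridine, pyridine, THF, 0 → 25 °C
Reagents that add atoms: none
Why: Fluoride-mediated Si–O cleavage under buffered conditions should leave the angelate, the benzyl-type ether and both exocyclic alkenes intact.

Step 16
Reactants: 27 the C2 alcohol from step 15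
Product: 28 (1Z,2S,3aR,5S,6S,7S,7aR)-2-(acetyloxy)-1-ethylidene-6-[(4-methoxyphenyl)methoxy]-4-methylidene-7-(propan-2-yl)octahydro-1H-inden-5-yl (2Z)-2-methylbut-2-enoate
Conditions: Ac2O, pyridine, DMAP (cat.), CH2Cl2, 25 °C
Reagents that add atoms: acetic anhydride, CC(=O)OC(C)=O
Why: Standard DMAP-catalysed acetylation of the only free (allylic, secondary) hydroxyl.

Step 17
Reactants: 28 the acetate from step 16
Product: 29 (1Z,2S,3aR,5S,6S,7S,7aR)-2-(acetyloxy)-1-ethylidene-6-hydroxy-4-methylidene-7-(propan-2-yl)octahydro-1H-inden-5-yl (2Z)-2-methylbut-2-enoate (target)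
Conditions: DDQ, CH2Cl2/pH 7 buffer, 0 °C
Reagents that add atoms: none
Why: Oxidative cleavage of the 4-methoxybenzyl ether by DDQ frees the C6 hydroxyl; the trans-diaxial relation to the C5 angelate should prevent acyl migration.

**Compound list**

1 | methyl 4-chloro-4-oxobutanoate | COC(=O)CCC(Cl)=O | starting material
2 | tributyl(prop-1-yn-1-yl)stannane | CC#C[Sn](CCCC)(CCCC)CCCC | starting material
3 | methyl 4-oxohept-5-ynoate | COC(=O)CCC(=O)C#CC | intermediate
4 | methyl (4S)-4-hydroxyhept-5-ynoate | COC(=O)CC[C@H](O)C#CC | intermediate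
5 | methyl (4S,5E)-4-hydroxy-5-(tributylstannyl)hept-5-enoate | COC(=O)CC[C@H](O)/C(=C\C)[Sn](CCCC)(CCCC)CCCC | intermediate
6 | methyl (4S,5E)-4-{[tert-butyl(dimethyl)silyl]oxy}-5-(tributylstannyl)hept-5-enoate | COC(=O)CC[C@H](O[Si](C)(C)C(C)(C)C)/C(=C\C)[Sn](CCCC)(CCCC)CCCC | intermediate
7 | ethynylmagnesium bromide | C#C[Mg]Br | starting material
8 | (4S,5E)-4-{[tert-butyl(dimethyl)silyl]oxy}-N-methoxy-N-methyl-5-(tributylstannyl)hept-5-enamide (Weinreb amide, not isolated) | CON(C)C(=O)CC[C@H](O[Si](C)(C)C(C)(C)C)/C(=C\C)[Sn](CCCC)(CCCC)CCCC | intermediate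
9 | (6S,7E)-6-{[tert-butyl(dimethyl)silyl]oxy}-7-(tributylstannyl)non-7-en-1-yn-3-one | C#CC(=O)CC[C@H](O[Si](C)(C)C(C)(C)C)/C(=C\C)[Sn](CCCC)(CCCC)CCCC | intermediate
10 | (4-methoxyphenyl)methanol | COc1ccc(CO)cc1 | starting material
11 | (1E,6S,7E)-6-{[tert-butyl(dimethyl)silyl]oxy}-1-[(4-methoxyphenyl)methoxy]-7-(tributylstannyl)nona-1,7-dien-3-one | COc1ccc(CO/C=C/C(=O)CC[C@H](O[Si](C)(C)C(C)(C)C)/C(=C\C)[Sn](CCCC)(CCCC)CCCC)cc1 | intermediate
12 | (1E,3Z,6S,7E)-6-{[tert-butyl(dimethyl)silyl]oxy}-1-[(4-methoxyphenyl)methoxy]-7-(tributylstannyl)nona-1,3,7-trien-3-yl trifluoromethanesulfonate | COc1ccc(CO/C=C/C(OS(=O)(=O)C(F)(F)F)=C/C[C@H](O[Si](C)(C)C(C)(C)C)/C(=C\C)[Sn](CCCC)(CCCC)CCCC)cc1 | intermediate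
13 | [(trimethylsilyl)methyl]magnesium chloride | C[Si](C)(C)C[Mg]Cl | starting material
14 | (1E,3Z,6S,7E)-6-{[tert-butyl(dimethyl)silyl]oxy}-1-[(4-methoxyphenyl)methoxy]-7-(tributylstannyl)-3-[(trimethylsilyl)methyl]nona-1,3,7-triene | COc1ccc(CO/C=C/C(C[Si](C)(C)C)=C/C[C@H](O[Si](C)(C)C(C)(C)C)/C(=C\C)[Sn](CCCC)(CCCC)CCCC)cc1 | intermediate
15 | but-3-yn-2-one | CC(=O)C#C | starting material
16 | (Z)-4-iodobut-3-en-2-one (not isolated) | CC(=O)/C=C\I | intermediate
17 | (E)-4-iodobut-3-en-2-one | CC(=O)/C=C/I | intermediate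
18 | (3E,6S,8Z,10E)-6-{[tert-butyl(dimethyl)silyl]oxy}-5-[(Z)-ethylidene]-11-[(4-methoxyphenyl)methoxy]-9-[(trimethylsilyl)methyl]undeca-3,8,10-trien-2-one (tetraenone, not isolated) | COc1ccc(CO/C=C/C(C[Si](C)(C)C)=C/C[C@H](O[Si](C)(C)C(C)(C)C)/C(=C\C)/C=C/C(C)=O)cc1 | intermediate
19 | 1-[(1Z,2S,3aR,6R,7S,7aR)-2-{[tert-butyl(dimethyl)silyl]oxy}-1-ethylidene-6-[(4-methoxyphenyl)methoxy]-4-[(trimethylsilyl)methyl]-2,3,3a,6,7,7a-hexahydro-1H-inden-7-yl]ethan-1-one (trans-fused; H-3a β, H-7a α, 2-O α, 6-O α, 7-acetyl α) | C[Si](C)(C)CC=1[C@@H]2C[C@H](O[Si](C)(C)C(C)(C)C)/C(=C\C)[C@H]2[C@H](C(C)=O)[C@H](OCc3ccc(OC)cc3)C=1 | intermediate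
20 | tert-butyl({(1Z,2S,3aR,6R,7R,7aR)-1-ethylidene-6-[(4-methoxyphenyl)methoxy]-7-(prop-1-en-2-yl)-4-[(trimethylsilyl)methyl]-2,3,3a,6,7,7a-hexahydro-1H-inden-2-yl}oxy)dimethylsilane | C[Si](C)(C)CC=1[C@@H]2C[C@H](O[Si](C)(C)C(C)(C)C)/C(=C\C)[C@H]2[C@H](C(C)=C)[C@H](OCc3ccc(OC)cc3)C=1 | intermediate
21 | tert-butyl({(1Z,2S,3aR,6S,7S,7aR)-1-ethylidene-6-[(4-methoxyphenyl)methoxy]-7-(propan-2-yl)-4-[(trimethylsilyl)methyl]-2,3,3a,6,7,7a-hexahydro-1H-inden-2-yl}oxy)dimethylsilane | C[Si](C)(C)CC=1[C@@H]2C[C@H](O[Si](C)(C)C(C)(C)C)/C(=C\C)[C@H]2[C@H](C(C)C)[C@H](OCc3ccc(OC)cc3)C=1 | intermediate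
22 | 4β,5β-epoxide of 21 (epoxysilane; oxygen syn to H-3a and anti to the C6 ether; not isolated) | C[Si](C)(C)C[C@@]12O[C@@H]1[C@@H](OCc4ccc(OC)cc4)[C@@H](C(C)C)[C@@H]3/C(=C/C)[C@@H](O[Si](C)(C)C(C)(C)C)C[C@@H]23 | intermediate
23 | (1Z,2S,3aR,5S,6S,7S,7aR)-2-{[tert-butyl(dimethyl)silyl]oxy}-1-ethylidene-6-[(4-methoxyphenyl)methoxy]-4-methylidene-7-(propan-2-yl)octahydro-1H-inden-5-ol | C=C1[C@@H]2C[C@H](O[Si](C)(C)C(C)(C)C)/C(=C\C)[C@H]2[C@H](C(C)C)[C@H](OCc3ccc(OC)cc3)[C@H]1O | intermediate
24 | angelic acid, (2Z)-2-methylbut-2-enoic acid | C/C=C(/C)C(=O)O | starting material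
25 | (2Z)-2-methylbut-2-enoic 2,4,6-trichlorobenzoic anhydride (mixed anhydride, not isolated) | C/C=C(/C)C(=O)OC(=O)c1c(Cl)cc(Cl)cc1Cl | intermediate
26 | (1Z,2S,3aR,5S,6S,7S,7aR)-2-{[tert-butyl(dimethyl)silyl]oxy}-1-ethylidene-6-[(4-methoxyphenyl)methoxy]-4-methylidene-7-(propan-2-yl)octahydro-1H-inden-5-yl (2Z)-2-methylbut-2-enoate | C=C1[C@@H]2C[C@H](O[Si](C)(C)C(C)(C)C)/C(=C\C)[C@H]2[C@H](C(C)C)[C@H](OCc3ccc(OC)cc3)[C@H]1OC(=O)/C(C)=C\C | intermediate
27 | (1Z,2S,3aR,5S,6S,7S,7aR)-1-ethylidene-2-hydroxy-6-[(4-methoxyphenyl)methoxy]-4-methylidene-7-(propan-2-yl)octahydro-1H-inden-5-yl (2Z)-2-methylbut-2-enoate | C=C1[C@@H]2C[C@H](O)/C(=C\C)[C@H]2[C@H](C(C)C)[C@H](OCc3ccc(OC)cc3)[C@H]1OC(=O)/C(C)=C\C | intermediate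
28 | (1Z,2S,3aR,5S,6S,7S,7aR)-2-(acetyloxy)-1-ethylidene-6-[(4-methoxyphenyl)methoxy]-4-methylidene-7-(propan-2-yl)octahydro-1H-inden-5-yl (2Z)-2-methylbut-2-enoate | C=C1[C@@H]2C[C@H](OC(C)=O)/C(=C\C)[C@H]2[C@H](C(C)C)[C@H](OCc3ccc(OC)cc3)[C@H]1OC(=O)/C(C)=C\C | intermediate
29 | (1Z,2S,3aR,5S,6S,7S,7aR)-2-(acetyloxy)-1-ethylidene-6-hydroxy-4-methylidene-7-(propan-2-yl)octahydro-1H-inden-5-yl (2Z)-2-methylbut-2-enoate | C=C1[C@@H]2C[C@H](OC(C)=O)/C(=C\C)[C@H]2[C@H](C(C)C)[C@H](O)[C@H]1OC(=O)/C(C)=C\C | target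

**Step count**

Total steps: 17. Longest linear sequence: 16 steps (steps 1–8 and 10–17; step 9 is a one-step side branch).

**Steps most likely to fail**

Step 10. What may go wrong: insufficient endo/exo or facial discrimination in the cycloaddition (cis-fused or face-isomeric adducts), slow transmetalation of the hindered stannane with protodestannylation, or intermolecular cycloaddition of the diene with the iodoenone before coupling. The fallback sets out from 14 and returns at 19. 14 is coupled under the same Stille conditions at 0 °C with (4R)-4-benzyl-3-[(2E)-3-iodoprop-2-enoyl]-1,3-oxazolidin-2-one F1, itself made from (E)-3-iodoacrylic acid and (R)-4-benzyl-1,3-oxazolidin-2-one through the pivaloyl mixed anhydride (LiCl, Et3N). This gives the trienimide F2, which is handled cold. Me2AlCl in CH2Cl2 at −30 °C chelates the imide, so that the auxiliary shields one face of the dienophile and the endo cycloaddition should give the imide cycloadduct F3, the auxiliary reinforcing the preference of the C2 stereocenter. Me3Al/MeNH(OMe)·HCl then gives the Weinreb amide F4, and MeMgBr in THF at 0 °C converts it into 19.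

Step 3. What may go wrong: delivery of tin to the methyl-bearing alkyne carbon, or lactonisation of the hydroxy ester before silylation. The fallback sets out from 3 and returns at 5. Ynone 3 is hydrostannylated before reduction (Bu3SnH, Pd(PPh3)4, THF, 0 °C); conjugation should direct tin to the carbon α to the carbonyl and give methyl (5E)-4-oxo-5-(tributylstannyl)hept-5-enoate F5. CBS reduction with the (R)-2-methyl oxazaborolidine and catecholborane in toluene at −78 °C then sets the carbinol center and gives 5, which is silylated at once.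

Step 13. What may go wrong: competing epoxidation of the ethylidene or of the newly formed methylidene, attack on the α face, or acid-induced rearrangement of the epoxide. The fallback sets out from 21 and returns at 23. Dihydroxylation with OsO4 (cat.) and NMO in acetone/H2O, which responds more strongly to steric shielding and stops at the diol, should give the 4β,5β-diol F6 (a β-hydroxysilane). KH in THF at 0 °C then brings about Peterson elimination of the tertiary alkoxide and the silyl group and gives 23.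

**Further compounds**

F1 | step 10 | (4R)-4-benzyl-3-[(2E)-3-iodoprop-2-enoyl]-1,3-oxazolidin-2-one | O=C1OC[C@@H](Cc2ccccc2)N1C(=O)/C=C/I
F2 | step 10 | (4R)-4-benzyl-3-[(2E,5S,7Z,9E)-5-{[tert-butyl(dimethyl)silyl]oxy}-4-[(Z)-ethylidene]-10-[(4-methoxyphenyl)methoxy]-8-[(trimethylsilyl)methyl]deca-2,7,9-trienoyl]-1,3-oxazolidin-2-one (trienimide) | COc1ccc(CO/C=C/C(C[Si](C)(C)C)=C/C[C@H](O[Si](C)(C)C(C)(C)C)/C(=C\C)/C=C/C(=O)N2[C@H](Cc3ccccc3)COC2=O)cc1
F3 | step 10 | imide cycloadduct: analogue of 19 in which the C7 acetyl group is replaced by the (4R)-4-benzyl-2-oxo-1,3-oxazolidine-3-carbonyl group, ring configuration as in 19 | C[Si](C)(C)CC=1[C@@H]2C[C@H](O[Si](C)(C)C(C)(C)C)/C(=C\C)[C@H]2[C@H](C(=O)N3[C@H](Cc4ccccc4)COC3=O)[C@H](OCc5ccc(OC)cc5)C=1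
F4 | step 10 | Weinreb amide: analogue of 19 in which the C7 acetyl group is replaced by C(=O)N(OMe)Me, ring configuration as in 19 | C[Si](C)(C)CC=1[C@@H]2C[C@H](O[Si](C)(C)C(C)(C)C)/C(=C\C)[C@H]2[C@H](C(=O)N(C)OC)[C@H](OCc3ccc(OC)cc3)C=1
F5 | step 3 | methyl (5E)-4-oxo-5-(tributylstannyl)hept-5-enoate | COC(=O)CCC(=O)/C(=C\C)[Sn](CCCC)(CCCC)CCCC
F6 | step 13 | 4β,5β-diol of 21: 2α-silyloxy, 6α-(4-methoxybenzyl)oxy, 7α-isopropyl, 4α-(trimethylsilyl)methyl, both hydroxyls β | C[Si](C)(C)C[C@]1(O)[C@@H]2C[C@H](O[Si](C)(C)C(C)(C)C)/C(=C\C)[C@H]2[C@H](C(C)C)[C@H](OCc3ccc(OC)cc3)[C@H]1O
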